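**Plan**

1. Locants (germacrane type): C1 furanone C=O, C2 furanone CH, C3 enol-ether carbon, C4 CHMe, C5 CH2, C6 acyloxy CH, C7=C11 butenolide, C8 enol-lactone carbon, C9 =CH, C10 quaternary C–O, C12 lactone C=O, C13 CH2OAc.
2. Retrosynthetic cuts, in order: C6 ester and C13 acetate; C8=C9 (opens the ten-membered ring); C1–C2 and O–C10 of the furanone (methyl ketone + methyl (R)-2-methylglycidate); butenolide back to a 2-silylfuran; C6–C7 (4-lithiofuran + (S)-methylsuccinic anhydride).
3. Forward order: furan (bought) → temporary γ-lactone (becomes the C3 methyl ketone) → 3(2H)-furanone (step 8) → butenolide (furan oxidation) → ten-membered carbocycle with the enol-lactone double bond (step 11) → acylations.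
4. Enabling feature: in the furanone ring O–C3=C2–C1(=O)–C10, the fully substituted C10 carries the ring oxygen next to C9. C9–C10 can therefore be an oxirane whose ester carbon is C1; one ketone enolate supplies C2 and the ring oxygen, one glycidate supplies C1, C9, C10 and the methyl group.
5. Stereochemistry: C4 from (S)-methylsuccinic acid; C6 by catalyst-controlled transfer hydrogenation; C10 by inversion at the oxirane carbon; C8=C9 geometry enforced by the nine-membered oxa-bridged ring; side-chain Z geometry from a butenolide.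

Key step: step 8

Remark: methyl (R)-2-methyloxirane-2-carboxylate (11) is taken as a purchasable enantiopure building block; otherwise it follows from 2-methylprop-2-en-1-ol by asymmetric epoxidation, oxidation to the acid and esterification.

**Route**

Step 1
Reactants: 1 furan-3-ylmethanol
Product: 2 tert-butyl(furan-3-ylmethoxy)dimethylsilane
Conditions: TBSCl, imidazole, DMF, 0 °C → rt
Reagents that add atoms: tert-butyldimethylsilyl chloride, CC(C)(C)[Si](C)(C)Cl
Why: Imidazole-promoted silylation of a primary alcohol installs the silyl group that is moved to carbon in step 2.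

Step 2
Reactants: 2 tert-butyl(furan-3-ylmethoxy)dimethylsilane
Product: 3 [2-(tert-butyldimethylsilyl)furan-3-yl]methanol
Conditions: n-BuLi, HMPA, THF, −78 → 0 °C; then H2O
Reagents that add atoms: none
Why: C2-lithiation of the 3-(silyloxymethyl)furan followed by 1,4 O→C silyl migration (retro-Brook rearrangement) is known for this furan class and marks with silicon the carbon (C12) that later becomes the lactone carbonyl.

Step 3
Reactants: 4 (S)-2-methylsuccinic acid
Product: 5 (S)-3-methyloxolane-2,5-dione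
Conditions: AcCl, reflux; distillation
Reagents that add atoms: none
Why: Cyclodehydration of the 1,4-diacid with acetyl chloride gives the five-membered anhydride and leaves the C4 stereocentre untouched.

Step 4
Reactants: 3 [2-(tert-butyldimethylsilyl)furan-3-yl]methanol; 5 (S)-3-methyloxolane-2,5-dione
Product: 6 (S)-4-[5-(tert-butyldimethylsilyl)-4-(hydroxymethyl)furan-3-yl]-2-methyl-4-oxobutanoic acid
Conditions: 3, n-BuLi (2.2 equiv), DME, 0 °C; then 5, THF, −78 °C; aq HCl
Reagents that add atoms: none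
Why: Alkoxide-directed lithiation of the 2-silylated 3-(hydroxymethyl)furan at C4 is known, and the aryllithium should open the anhydride at the less hindered CH2-flanked carbonyl (nucleophilic acyl substitution), the neighbouring alkoxide capturing the new ketone as a hemiketal so that double addition is suppressed.

Step 5
Reactants: 6 (S)-4-[5-(tert-butyldimethylsilyl)-4-(hydroxymethyl)furan-3-yl]-2-methyl-4-oxobutanoic acid
Product: 8 (3S,5S)-5-[5-(tert-butyldimethylsilyl)-4-(hydroxymethyl)furan-3-yl]-3-methyloxolan-2-one, via hydroxy acid 7 (not isolated)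
Conditions: RuCl[(S,S)-TsDPEN](p-cymene) (1 mol %), HCO2H/Et3N (5:2), 30 °C; then TsOH (cat.), toluene, rt
Reagents that add atoms: none
Why: Noyori asymmetric transfer hydrogenation of the furyl (aryl) ketone with the (S,S) catalyst should set C6 as S under catalyst control (the sense known for aryl alkyl ketones), and the γ-hydroxy acid lactonises to the cis lactone.

Step 6
Reactants: 8 (3S,5S)-5-[5-(tert-butyldimethylsilyl)-4-(hydroxymethyl)furan-3-yl]-3-methyloxolan-2-one
Product: 9 (3S,5S)-5-[5-(tert-butyldimethylsilyl)-4-(hydroxymethyl)furan-3-yl]-5-hydroxy-3-methylpentan-2-one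
Conditions: MeLi (2.1 equiv), THF, −78 °C; AcOH quench at −78 °C
Reagents that add atoms: methyllithium, [Li]C
Why: Addition of methyllithium to the γ-lactone stops at the stable lithium lactolate at −78 °C (the second equivalent only deprotonates the primary alcohol), so the methyl ketone (in equilibrium with its lactol) should form without over-addition and without change at C4 or C6.

Step 7
Reactants: 9 (3S,5S)-5-[5-(tert-butyldimethylsilyl)-4-(hydroxymethyl)furan-3-yl]-5-hydroxy-3-methylpentan-2-one
Product: 10 (3S,5S)-5-[(tert-butyldimethylsilyl)oxy]-5-[5-(tert-butyldimethylsilyl)-4-{[(tert-butyldimethylsilyl)oxy]methyl}furan-3-yl]-3-methylpentan-2-one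
Conditions: TBSCl (2.5 equiv), imidazole, DMF, rt
Reagents that add atoms: tert-butyldimethylsilyl chloride, CC(C)(C)[Si](C)(C)Cl
Why: Silyl ether formation traps the open hydroxy ketone tautomer and protects both hydroxyl groups for the enolate chemistry of step 8.

Step 8
Reactants: 10 (3S,5S)-5-[(tert-butyldimethylsilyl)oxy]-5-[5-(tert-butyldimethylsilyl)-4-{[(tert-butyldimethylsilyl)oxy]methyl}furan-3-yl]-3-methylpentan-2-one; 11 methyl (R)-2-methyloxirane-2-carboxylate
Product: 13 (S)-5-{(2S,4S)-4-[(tert-butyldimethylsilyl)oxy]-4-[5-(tert-butyldimethylsilyl)-4-{[(tert-butyldimethylsilyl)oxy]methyl}furan-3-yl]butan-2-yl}-2-(hydroxymethyl)-2-methylfuran-3(2H)-one, via epoxy diketone 12 (not isolated)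
Conditions: LiHMDS (2.2 equiv), THF, −78 °C; 11, −78 → −20 °C; DMPU, −20 → 0 °C; AcOH
Reagents that add atoms: none
Why: Proposed new method: the kinetic lithium enolate of the methyl ketone (C2) is C-acylated by the glycidic ester (Claisen condensation, forming C1–C2), and the C3 oxygen of the resulting 1,3-diketonate then opens the oxirane at its quaternary carbon C10 (forming O–C10) and frees the C9 alkoxide. The closest known reactions are the Claisen acylation of ketone enolates, the base-induced cyclisation of α'-halo-1,3-diketones to 3(2H)-furanones and 5-exo openings of epoxides by tethered oxygen nucleophiles, so the step is an acylative, interrupted Feist–Benary-type annulation. The furanone ring closes 5-exo-tet, whereas the 6-endo attack at C9 is stereoelectronically disfavoured because the planar enolate oxygen cannot reach the backside of the C9–O bond. C10 is set by inversion at the (R)-configured oxirane carbon, which gives the S configuration of the target. The step needs enolisation at the methyl group and not at C4 (hindered amide at −78 °C), C- over O-acylation (lithium enolate with an ester) and release of the enolate oxygen from the lithium chelate for ring closure (DMPU); the butenolide is still masked as a 2-silylfuran and offers no competing acidic hydrogen. The lithium alkoxide product is protonated cold with acetic acid to forestall retro-aldol loss of formaldehyde.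

Step 9
Reactants: 13 (S)-5-{(2S,4S)-4-[(tert-butyldimethylsilyl)oxy]-4-[5-(tert-butyldimethylsilyl)-4-{[(tert-butyldimethylsilyl)oxy]methyl}furan-3-yl]butan-2-yl}-2-(hydroxymethyl)-2-methylfuran-3(2H)-one
Product: 14 (S)-5-{(2S,4S)-4-[(tert-butyldimethylsilyl)oxy]-4-[4-{[(tert-butyldimethylsilyl)oxy]methyl}-5-oxo-2,5-dihydrofuran-3-yl]butan-2-yl}-2-(hydroxymethyl)-2-methylfuran-3(2H)-one
Conditions: AcOOH (in AcOH), NaOAc, CH2Cl2, 0 °C → rt; then Et3N (cat.)
Reagents that add atoms: peracetic acid, CC(=O)OO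
Why: Peracid oxidation of 2-silylfurans to butenolides (attack at the silicon-bearing C=C, C→O silyl shift, protonation of the 2-silyloxyfuran) places the carbonyl regiospecifically at the former C–Si carbon C12 and leaves C8 as the CH2 needed in step 11, while the electron-poor furanone C=C should not be epoxidised.

Step 10
Reactants: 14 (S)-5-{(2S,4S)-4-[(tert-butyldimethylsilyl)oxy]-4-[4-{[(tert-butyldimethylsilyl)oxy]methyl}-5-oxo-2,5-dihydrofuran-3-yl]butan-2-yl}-2-(hydroxymethyl)-2-methylfuran-3(2H)-one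
Product: 15 (S)-5-{(2S,4S)-4-[(tert-butyldimethylsilyl)oxy]-4-[4-{[(tert-butyldimethylsilyl)oxy]methyl}-5-oxo-2,5-dihydrofuran-3-yl]butan-2-yl}-2-methyl-3-oxo-2,3-dihydrofuran-2-carbaldehyde
Conditions: Dess–Martin periodinane, CH2Cl2, 0 °C → rt
Reagents that add atoms: none
Why: Dess–Martin oxidation of the neopentyl primary alcohol gives the non-enolisable β-keto aldehyde (C10 is quaternary) under non-basic conditions, which avoids deformylation.

Step 11
Reactants: 15 (S)-5-{(2S,4S)-4-[(tert-butyldimethylsilyl)oxy]-4-[4-{[(tert-butyldimethylsilyl)oxy]methyl}-5-oxo-2,5-dihydrofuran-3-yl]butan-2-yl}-2-methyl-3-oxo-2,3-dihydrofuran-2-carbaldehyde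
Product: 18 (4S,6S,10S)-6,13-bis[(tert-butyldimethylsilyl)oxy]-3,10-epoxy-1-oxogermacra-2,7(11),8-trien-12,8-olide, via silyloxyfuran aldehyde 16 (not isolated), via aldol silyl ether 17 (not isolated)
Conditions: TBSOTf (1.2 equiv), i-Pr2NEt, CH2Cl2 (1 mM, slow addition of 15), −78 → 0 °C; then DBU, 0 °C
Reagents that add atoms: none
Why: Soft enolisation of the butenolide to the aromatic 2-silyloxyfuran, silyl triflate-promoted intramolecular vinylogous Mukaiyama aldol addition of C8 to the C9 aldehyde and DBU-induced E1cB loss of silanolate (a known one-pot aldol/elimination route to γ-ylidenebutenolides) close the ten-membered carbocycle, and the new C8=C9 bond lies in the nine-membered ring C3–O–C10–C9–C8–C7–C6–C5–C4, which only accommodates C7 and C10 cis, i.e. the E enol lactone of the target.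

Step 12
Reactants: 18 (4S,6S,10S)-6,13-bis[(tert-butyldimethylsilyl)oxy]-3,10-epoxy-1-oxogermacra-2,7(11),8-trien-12,8-olide
Product: 19 (4S,6S,10S)-6,13-dihydroxy-3,10-epoxy-1-oxogermacra-2,7(11),8-trien-12,8-olide
Conditions: HF·pyridine, pyridine, THF, 0 °C → rt
Reagents that add atoms: none
Why: Buffered HF·pyridine cleaves both silyl ethers through Si–F bond formation without the base that would endanger the enol lactone and the furanone.

Step 13
Reactants: 19 (4S,6S,10S)-6,13-dihydroxy-3,10-epoxy-1-oxogermacra-2,7(11),8-trien-12,8-olide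
Product: 20 (4S,6S,10S)-13-acetoxy-6-hydroxy-3,10-epoxy-1-oxogermacra-2,7(11),8-trien-12,8-olide
Conditions: Ac2O (1.05 equiv), 2,4,6-collidine, CH2Cl2, −40 °C
Reagents that add atoms: acetic anhydride, CC(=O)OC(C)=O
Why: Kinetically selective acylation: the unhindered primary allylic alcohol should react much faster than the ring-bound secondary C6 alcohol at low temperature with one equivalent of anhydride.

Step 14
Reactants: 21 4-methylfuran-2(5H)-one
Product: 22 sodium (Z)-4-hydroxy-3-methylbut-2-enoate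
Conditions: NaOH (1.0 equiv), H2O/MeOH, rt; evaporation
Reagents that add atoms: sodium hydroxide, [Na+].[OH-]
Why: Saponification opens the butenolide with the ring double-bond geometry preserved, which fixes the Z configuration of the side chain.

Step 15
Reactants: 22 sodium (Z)-4-hydroxy-3-methylbut-2-enoate
Product: 24 (Z)-4-[(tert-butyldimethylsilyl)oxy]-3-methylbut-2-enoic acid, via bis-silyl derivative 23 (not isolated)
Conditions: TBSCl (2.2 equiv), imidazole, DMF, rt; then THF/H2O/AcOH (cat.), 0 °C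
Reagents that add atoms: tert-butyldimethylsilyl chloride, CC(C)(C)[Si](C)(C)Cl
Why: Silylation of both oxygens outruns relactonisation and the labile silyl ester is hydrolysed selectively on aqueous work-up, a known way to (Z)-4-silyloxy-2-enoic acids.

Step 16
Reactants: 20 (4S,6S,10S)-13-acetoxy-6-hydroxy-3,10-epoxy-1-oxogermacra-2,7(11),8-trien-12,8-olide; 24 (Z)-4-[(tert-butyldimethylsilyl)oxy]-3-methylbut-2-enoic acid
Product: 25 (4S,6S,10S)-13-acetoxy-6-{(Z)-4-[(tert-butyldimethylsilyl)oxy]-3-methylbut-2-enoyloxy}-3,10-epoxy-1-oxogermacra-2,7(11),8-trien-12,8-olide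
Conditions: 24, 2,4,6-trichlorobenzoyl chloride, Et3N, toluene, rt; then 20, DMAP, rt
Reagents that add atoms: none
Why: Yamaguchi esterification through the mixed anhydride acylates the hindered secondary alcohol under mild conditions under which Z-configured enoates are known to keep their geometry.

Step 17
Reactants: 25 (4S,6S,10S)-13-acetoxy-6-{(Z)-4-[(tert-butyldimethylsilyl)oxy]-3-methylbut-2-enoyloxy}-3,10-epoxy-1-oxogermacra-2,7(11),8-trien-12,8-olide
Product: 26 CNP0269057.1, (4S,6S,10S)-13-acetoxy-6-[(Z)-4-hydroxy-3-methylbut-2-enoyloxy]-3,10-epoxy-1-oxogermacra-2,7(11),8-trien-12,8-olide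
Conditions: HF·pyridine, pyridine, THF, 0 °C
Reagents that add atoms: none
Why: Buffered fluoride desilylation at 0 °C frees the primary alcohol while the acetate, the enol lactone and the furanone stay intact and relactonisation of the Z-γ-hydroxy enoate (which would expel the C6 alcohol) should be slow.

**Compound list**

1 | furan-3-ylmethanol | OCc1ccoc1 | starting material
2 | tert-butyl(furan-3-ylmethoxy)dimethylsilane | CC(C)(C)[Si](C)(C)OCc1ccoc1 | intermediate
3 | [2-(tert-butyldimethylsilyl)furan-3-yl]methanol | CC(C)(C)[Si](C)(C)c1occc1CO | intermediate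
4 | (S)-2-methylsuccinic acid | C[C@@H](CC(=O)O)C(=O)O | starting material
5 | (S)-3-methyloxolane-2,5-dione | C[C@H]1CC(=O)OC1=O | intermediate
6 | (S)-4-[5-(tert-butyldimethylsilyl)-4-(hydroxymethyl)furan-3-yl]-2-methyl-4-oxobutanoic acid | C[C@@H](CC(=O)c1coc([Si](C)(C)C(C)(C)C)c1CO)C(=O)O | intermediate
7 | (2S,4S)-4-[5-(tert-butyldimethylsilyl)-4-(hydroxymethyl)furan-3-yl]-4-hydroxy-2-methylbutanoic acid (hydroxy acid) | C[C@@H](C[C@H](O)c1coc([Si](C)(C)C(C)(C)C)c1CO)C(=O)O | intermediate
8 | (3S,5S)-5-[5-(tert-butyldimethylsilyl)-4-(hydroxymethyl)furan-3-yl]-3-methyloxolan-2-one (cis lactone) | C[C@H]1C[C@@H](c2coc([Si](C)(C)C(C)(C)C)c2CO)OC1=O | intermediate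
9 | (3S,5S)-5-[5-(tert-butyldimethylsilyl)-4-(hydroxymethyl)furan-3-yl]-5-hydroxy-3-methylpentan-2-one | CC(=O)[C@@H](C)C[C@H](O)c1coc([Si](C)(C)C(C)(C)C)c1CO | intermediate
10 | (3S,5S)-5-[(tert-butyldimethylsilyl)oxy]-5-[5-(tert-butyldimethylsilyl)-4-{[(tert-butyldimethylsilyl)oxy]methyl}furan-3-yl]-3-methylpentan-2-one | CC(=O)[C@@H](C)C[C@H](O[Si](C)(C)C(C)(C)C)c1coc([Si](C)(C)C(C)(C)C)c1CO[Si](C)(C)C(C)(C)C | intermediate
11 | methyl (R)-2-methyloxirane-2-carboxylate | COC(=O)[C@@]1(C)CO1 | starting material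
12 | (4S,6S)-6-[(tert-butyldimethylsilyl)oxy]-6-[5-(tert-butyldimethylsilyl)-4-{[(tert-butyldimethylsilyl)oxy]methyl}furan-3-yl]-4-methyl-1-[(R)-2-methyloxiran-2-yl]hexane-1,3-dione (epoxy diketone) | O=C(CC(=O)[C@@H](C)C[C@H](O[Si](C)(C)C(C)(C)C)c1coc([Si](C)(C)C(C)(C)C)c1CO[Si](C)(C)C(C)(C)C)[C@@]2(C)CO2 | intermediate
13 | (S)-5-{(2S,4S)-4-[(tert-butyldimethylsilyl)oxy]-4-[5-(tert-butyldimethylsilyl)-4-{[(tert-butyldimethylsilyl)oxy]methyl}furan-3-yl]butan-2-yl}-2-(hydroxymethyl)-2-methylfuran-3(2H)-one | OC[C@]1(C)OC(=CC1=O)[C@@H](C)C[C@H](O[Si](C)(C)C(C)(C)C)c1coc([Si](C)(C)C(C)(C)C)c1CO[Si](C)(C)C(C)(C)C | intermediate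
14 | (S)-5-{(2S,4S)-4-[(tert-butyldimethylsilyl)oxy]-4-[4-{[(tert-butyldimethylsilyl)oxy]methyl}-5-oxo-2,5-dihydrofuran-3-yl]butan-2-yl}-2-(hydroxymethyl)-2-methylfuran-3(2H)-one | OC[C@]1(C)OC(=CC1=O)[C@@H](C)C[C@H](O[Si](C)(C)C(C)(C)C)C1=C(CO[Si](C)(C)C(C)(C)C)C(=O)OC1 | intermediate
15 | (S)-5-{(2S,4S)-4-[(tert-butyldimethylsilyl)oxy]-4-[4-{[(tert-butyldimethylsilyl)oxy]methyl}-5-oxo-2,5-dihydrofuran-3-yl]butan-2-yl}-2-methyl-3-oxo-2,3-dihydrofuran-2-carbaldehyde | O=C[C@]1(C)OC(=CC1=O)[C@@H](C)C[C@H](O[Si](C)(C)C(C)(C)C)C1=C(CO[Si](C)(C)C(C)(C)C)C(=O)OC1 | intermediate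
16 | (S)-5-{(2S,4S)-4-[(tert-butyldimethylsilyl)oxy]-4-[5-[(tert-butyldimethylsilyl)oxy]-4-{[(tert-butyldimethylsilyl)oxy]methyl}furan-3-yl]butan-2-yl}-2-methyl-3-oxo-2,3-dihydrofuran-2-carbaldehyde (silyloxyfuran aldehyde) | O=C[C@]1(C)OC(=CC1=O)[C@@H](C)C[C@H](O[Si](C)(C)C(C)(C)C)c1coc(O[Si](C)(C)C(C)(C)C)c1CO[Si](C)(C)C(C)(C)C | intermediate
17 | (4S,6S,10S)-6,9,13-tris[(tert-butyldimethylsilyl)oxy]-3,10-epoxy-1-oxogermacra-2,7(11)-dien-12,8-olide (aldol silyl ether, mixture at C8 and C9) | CC(C)(C)[Si](C)(C)OCC1=C2C(OC1=O)C(O[Si](C)(C)C(C)(C)C)[C@]3(C)OC(=CC3=O)[C@@H](C)C[C@@H]2O[Si](C)(C)C(C)(C)C | intermediate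
18 | (4S,6S,10S)-6,13-bis[(tert-butyldimethylsilyl)oxy]-3,10-epoxy-1-oxogermacra-2,7(11),8-trien-12,8-olide | CC(C)(C)[Si](C)(C)OCC1=C2/C(=C\[C@]3(C)OC(=CC3=O)[C@@H](C)C[C@@H]2O[Si](C)(C)C(C)(C)C)OC1=O | intermediate
19 | (4S,6S,10S)-6,13-dihydroxy-3,10-epoxy-1-oxogermacra-2,7(11),8-trien-12,8-olide | OCC1=C2/C(=C\[C@]3(C)OC(=CC3=O)[C@@H](C)C[C@@H]2O)OC1=O | intermediate
20 | (4S,6S,10S)-13-acetoxy-6-hydroxy-3,10-epoxy-1-oxogermacra-2,7(11),8-trien-12,8-olide | CC(=O)OCC1=C2/C(=C\[C@]3(C)OC(=CC3=O)[C@@H](C)C[C@@H]2O)OC1=O | intermediate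
21 | 4-methylfuran-2(5H)-one | CC1=CC(=O)OC1 | starting material
22 | sodium (Z)-4-hydroxy-3-methylbut-2-enoate | [Na+].[O-]C(=O)/C=C(/C)CO | intermediate
23 | tert-butyldimethylsilyl (Z)-4-[(tert-butyldimethylsilyl)oxy]-3-methylbut-2-enoate (bis-silyl derivative) | CC(C)(C)[Si](C)(C)OC(=O)/C=C(/C)CO[Si](C)(C)C(C)(C)C | intermediate
24 | (Z)-4-[(tert-butyldimethylsilyl)oxy]-3-methylbut-2-enoic acid | OC(=O)/C=C(/C)CO[Si](C)(C)C(C)(C)C | intermediate
25 | (4S,6S,10S)-13-acetoxy-6-{(Z)-4-[(tert-butyldimethylsilyl)oxy]-3-methylbut-2-enoyloxy}-3,10-epoxy-1-oxogermacra-2,7(11),8-trien-12,8-olide | CC(=O)OCC1=C2/C(=C\[C@]3(C)OC(=CC3=O)[C@@H](C)C[C@@H]2OC(=O)/C=C(/C)CO[Si](C)(C)C(C)(C)C)OC1=O | intermediate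
26 | CNP0269057.1, (4S,6S,10S)-13-acetoxy-6-[(Z)-4-hydroxy-3-methylbut-2-enoyloxy]-3,10-epoxy-1-oxogermacra-2,7(11),8-trien-12,8-olide | CC(=O)OCC1=C2/C(=C\[C@]3(C)OC(=CC3=O)[C@@H](C)C[C@@H]2OC(=O)/C=C(/C)CO)OC1=O | target

**Step count and risks**

Total step count: 17. Longest linear sequence: 14 steps (1, 2, 4 to 13, 16, 17).

Steps most likely to fail:

1. Step 8. The ring closure may go to the CH2 terminus of the oxirane (six-membered dihydropyranone), may not occur at all from the chelated diketonate, or the alkoxide formed may fragment by retro-aldol loss of formaldehyde. The fallback uses known chemistry, sets out from 10 and comes back at 13. The kinetic lithium enolate of 10 is acylated (Claisen condensation) with the ester methyl (S)-3-[(4-methoxybenzyl)oxy]-2-methyl-2-[(trimethylsilyl)oxy]propanoate F1, which is made from the S enantiomer of 11 by acid-catalysed opening of the oxirane at CH2 with 4-methoxybenzyl alcohol and silylation. This gives the α'-silyloxy 1,3-diketone F2. TsOH (cat.) in wet benzene removes the trimethylsilyl group and cyclodehydrates the α'-hydroxy 1,3-diketone to the furanone 4-methoxybenzyl ether F3. Here the tertiary hydroxyl oxygen becomes the ring oxygen and C10 keeps its configuration, which is why the S ester is used. DDQ in buffered CH2Cl2/H2O then frees the primary alcohol and gives 13.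

2. Step 11. Intermolecular aldol oligomerisation may outrun ring closure, the silyloxymethyl group at C13 may ionise from the silyloxyfuran (1,4-elimination), or C4 may epimerise under DBU. The fallback closes the ring by olefination, sets out from 14 and comes back at 18. TESOTf/Et3N converts 14 into the 2-silyloxyfuran with the C9 hydroxyl silylated, and NBS at −78 °C brominates the γ-position to give the γ-bromobutenolide triethylsilyl ether F4. An Arbuzov reaction with P(OEt)3 gives the γ-phosphonate F5. Swern oxidation converts the primary triethylsilyl ether directly into the aldehyde phosphonate F6. LiCl/i-Pr2NEt in MeCN at high dilution then closes the ring by intramolecular Horner–Wadsworth–Emmons olefination to 18, the C8=C9 geometry again being dictated by the nine-membered ring.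

3. Step 9. The bulky tert-butyldimethylsilyl group on carbon may slow the C→O silyl shift, so that ring-opened enediones, protodesilylation or over-oxidation take over. The fallback sets out from 13 and comes back at 14. Sensitised photo-oxygenation (O2, hν, tetraphenylporphyrin, CH2Cl2, −78 °C) of the 2-silylfuran, in which the silyl group directs the breakdown of the endoperoxide so that the silicon-bearing carbon becomes the carboxyl carbon, gives the γ-hydroxybutenolide F7. NaBH4 in EtOH at −20 °C reduces its open-chain aldehyde tautomer, and acidification relactonises the hydroxy acid to 14.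

Further compounds

F1 | step 8 | methyl (S)-3-[(4-methoxybenzyl)oxy]-2-methyl-2-[(trimethylsilyl)oxy]propanoate | COc1ccc(COC[C@](C)(O[Si](C)(C)C)C(=O)OC)cc1
F2 | step 8 | (2S,5S,7S)-7-[(tert-butyldimethylsilyl)oxy]-7-[5-(tert-butyldimethylsilyl)-4-{[(tert-butyldimethylsilyl)oxy]methyl}furan-3-yl]-1-[(4-methoxybenzyl)oxy]-2,5-dimethyl-2-[(trimethylsilyl)oxy]heptane-3,4-dione-type α'-silyloxy 1,3-diketone (C3 and C1 carbonyls separated by CH2) | O=C(CC(=O)[C@@H](C)C[C@H](O[Si](C)(C)C(C)(C)C)c1coc([Si](C)(C)C(C)(C)C)c1CO[Si](C)(C)C(C)(C)C)[C@@](C)(O[Si](C)(C)C)COCc2ccc(OC)cc2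
F3 | step 8 | 4-methoxybenzyl ether of 13 | COc1ccc(COC[C@]2(C)OC(=CC2=O)[C@@H](C)C[C@H](O[Si](C)(C)C(C)(C)C)c3coc([Si](C)(C)C(C)(C)C)c3CO[Si](C)(C)C(C)(C)C)cc1
F4 | step 11 | γ-bromobutenolide triethylsilyl ether derived from 14 (bromine at C8, mixture of epimers) | CC[Si](CC)(CC)OC[C@]1(C)OC(=CC1=O)[C@@H](C)C[C@H](O[Si](C)(C)C(C)(C)C)C1=C(CO[Si](C)(C)C(C)(C)C)C(=O)OC1Br
F5 | step 11 | γ-(diethoxyphosphoryl)butenolide triethylsilyl ether | CC[Si](CC)(CC)OC[C@]1(C)OC(=CC1=O)[C@@H](C)C[C@H](O[Si](C)(C)C(C)(C)C)C1=C(CO[Si](C)(C)C(C)(C)C)C(=O)OC1P(=O)(OCC)OCC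
F6 | step 11 | aldehyde phosphonate | O=C[C@]1(C)OC(=CC1=O)[C@@H](C)C[C@H](O[Si](C)(C)C(C)(C)C)C1=C(CO[Si](C)(C)C(C)(C)C)C(=O)OC1P(=O)(OCC)OCC
F7 | step 9 | γ-hydroxybutenolide derived from 13 (hydroxyl at C8, mixture of epimers) | OC[C@]1(C)OC(=CC1=O)[C@@H](C)C[C@H](O[Si](C)(C)C(C)(C)C)C1=C(CO[Si](C)(C)C(C)(C)C)C(=O)OC1O
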